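**Assumption:** the target has no stereocentre (it is achiral), so no stereocontrol is needed; compound 1 is taken as a purchased catalogue building block.

**Retrosynthetic overview**
1. Target 10 ⇒ N1–C2 disconnection: an aza-ylide nitrogen closes 5-endo onto a bromoalkyne made in situ from a gem-dibromoolefin ⇒ azide 6.
2. 6 ⇒ C2=C3 olefination (Ramirez) of 2-azido-4,6-dibromobenzaldehyde 3; the CBr2 carbon brings in the C2 bromine.
3. 3 ⇒ N–C7a disconnection: SNAr of fluoride by azide in 2,4-dibromo-6-fluorobenzaldehyde 1.
4. Ring order: the benzene ring is bought with both aryl bromines in place; the pyrrole ring is the only ring formed, last, by C–N bond formation.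

**Route**

Step 1
Reactants: 1 2,4-dibromo-6-fluorobenzaldehyde; 2 sodium azide
Product: 3 2-azido-4,6-dibromobenzaldehyde
Conditions: NaN3 (1.2 equiv), DMSO, 23 °C, 12 h, dark; aqueous work-up below 40 °C
Reagents that add atoms: sodium azide, [Na+].[N-]=[N+]=[N-]
Why: SNAr (addition–elimination via a Meisenheimer adduct) in which the fluoride ortho to the formyl group leaves far faster than either bromide because addition at C–F is rate-limiting and favoured, while the low temperature keeps the o-azido aldehyde from cyclising to the anthranil.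

Step 2
Reactants: 3 2-azido-4,6-dibromobenzaldehyde; 4 carbon tetrabromide; 5 triphenylphosphine
Product: 6 1-azido-3,5-dibromo-2-(2,2-dibromoethenyl)benzene
Conditions: CBr4 (2.0 equiv), PPh3 (3.9 equiv), CH2Cl2, 0 °C, 30 min; then 3, 0 °C, 1 h; silica plug
Reagents that add atoms: carbon tetrabromide, BrC(Br)(Br)Br
Why: Ramirez gem-dibromoolefination (Wittig-type, first stage of the Corey–Fuchs sequence) with pre-formed Ph3P=CBr2, which adds to the aldehyde much faster than to the azide, and with no free PPh3 left to start a Staudinger reaction; the new alkene carbon carries two identical bromines, so there is no E/Z issue.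

Step 3
Reactants: 6 1-azido-3,5-dibromo-2-(2,2-dibromoethenyl)benzene; 5 triphenylphosphine
Product: 10 2,4,6-tribromo-1H-indole, via iminophosphorane 7 (not isolated), via bromoalkyne 8 (not isolated), via N-phosphonioindole bromide 9 (not isolated)
Conditions: PPh3 (1.05 equiv), MeCN, 23 °C, 2 h; then DBU (1.5 equiv), 50 °C, 4 h; then H2O, 50 °C, 1 h
Reagents that add atoms: none
Why: Proposed new method: the Staudinger aza-ylide serves as a traceless, neutral N-nucleophile — PPh3 converts the azide to iminophosphorane 7 (fully consumed before base is added), DBU eliminates HBr from the gem-dibromoolefin to give 1-bromoalkyne 8 (known E2), the ylide nitrogen (far more nucleophilic than ArNH2 and needing no deprotonation) adds 5-endo-dig to the bromine-bearing alkyne carbon with C3 protonated by DBU·H+ to give 9, and water then attacks phosphorus to expel the indolide as the best leaving group, releasing free N–H 10 and Ph3PO without any transition metal that could touch the three C–Br bonds; the closest known reaction types are the base-promoted (Cs2CO3 or TBAF) cyclisation of N-sulfonyl 2-(2,2-dibromovinyl)anilines to 2-bromoindoles and the N-alkylation/hydrolysis chemistry of Staudinger iminophosphoranes.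

**Compound list**
1 | 2,4-dibromo-6-fluorobenzaldehyde | O=Cc1c(F)cc(Br)cc1Br | starting material
2 | sodium azide | [Na+].[N-]=[N+]=[N-] | starting material
3 | 2-azido-4,6-dibromobenzaldehyde | O=Cc1c(N=[N+]=[N-])cc(Br)cc1Br | intermediate
4 | carbon tetrabromide | BrC(Br)(Br)Br | starting material
5 | triphenylphosphine | c1ccc(cc1)P(c1ccccc1)c1ccccc1 | starting material
6 | 1-azido-3,5-dibromo-2-(2,2-dibromoethenyl)benzene | BrC(Br)=Cc1c(N=[N+]=[N-])cc(Br)cc1Br | intermediate
7 | iminophosphorane: 3,5-dibromo-2-(2,2-dibromoethenyl)-N-(triphenyl-λ5-phosphanylidene)aniline | BrC(Br)=Cc1c(N=P(c2ccccc2)(c2ccccc2)c2ccccc2)cc(Br)cc1Br | intermediate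
8 | bromoalkyne: 3,5-dibromo-2-(bromoethynyl)-N-(triphenyl-λ5-phosphanylidene)aniline | BrC#Cc1c(N=P(c2ccccc2)(c2ccccc2)c2ccccc2)cc(Br)cc1Br | intermediate
9 | N-phosphonioindole bromide: triphenyl(2,4,6-tribromo-1H-indol-1-yl)phosphonium bromide | [Br-].Brc1cc(Br)c2cc(Br)n([P+](c3ccccc3)(c3ccccc3)c3ccccc3)c2c1 | intermediate
10 | 2,4,6-tribromo-1H-indole | Brc1cc(Br)c2cc(Br)[nH]c2c1 | target

**Total step count:** 3
**Longest linear sequence:** 3

**Steps most likely to fail, with fallbacks**

Step 3 (proposed new step; highest risk). The aza-ylide may be too weak a nucleophile for the bromoalkyne, or DBU may debrominate the bromoalkyne. The fallback uses known chemistry, sets out from 6 and comes back at 10. Staudinger reduction of 6 (PPh3, THF/H2O, 50 °C) gives 3,5-dibromo-2-(2,2-dibromoethenyl)aniline F1. Mesylation (MsCl, pyridine, CH2Cl2, 0 °C) gives N-[3,5-dibromo-2-(2,2-dibromoethenyl)phenyl]methanesulfonamide F2. The established base-promoted, metal-free cyclisation of N-sulfonyl 2-(2,2-dibromovinyl)anilines (Cs2CO3, DMSO, 80 °C) gives 2,4,6-tribromo-1-(methanesulfonyl)-1H-indole F3. Aqueous NaOH in MeOH/THF (50 °C) then cleaves the N-mesyl group to give 10.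

Step 2. The phosphine or ylide may attack the azide, or the doubly ortho-substituted aldehyde may react slowly. The fallback sets out from 3 and comes back at 6 by a phosphine-free olefination. Hydrazine hydrate (EtOH, 23 °C) converts 3 into (E)-(2-azido-4,6-dibromobenzylidene)hydrazine F4. The copper-catalysed olefination of N-unsubstituted hydrazones with 4 (CuCl 10 mol %, aq NH3, DMSO, 23 °C) then gives 6 with loss of N2; no P(III) is present, so the azide is safe.

Step 1. The SNAr may be sluggish, and heating it risks anthranil formation or bromide displacement. The fallback sets out from 1 and comes back at 3 by amination followed by diazotisation/azidation. Aqueous NH3 in DMSO (sealed tube, 80 °C; acidic work-up hydrolyses the aldimine) displaces fluoride to give 2-amino-4,6-dibromobenzaldehyde F5. NaNO2 in H2SO4/AcOH (0 °C) gives 3,5-dibromo-2-formylbenzenediazonium hydrogen sulfate F6, which NaN3 (0 °C) converts into 3.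

**Further compounds**
F1 | step 3 | 3,5-dibromo-2-(2,2-dibromoethenyl)aniline | Nc1cc(Br)cc(Br)c1C=C(Br)Br
F2 | step 3 | N-[3,5-dibromo-2-(2,2-dibromoethenyl)phenyl]methanesulfonamide | CS(=O)(=O)Nc1cc(Br)cc(Br)c1C=C(Br)Br
F3 | step 3 | 2,4,6-tribromo-1-(methanesulfonyl)-1H-indole | CS(=O)(=O)n1c(Br)cc2c(Br)cc(Br)cc21
F4 | step 2 | (E)-(2-azido-4,6-dibromobenzylidene)hydrazine | N/N=C/c1c(N=[N+]=[N-])cc(Br)cc1Br
F5 | step 1 | 2-amino-4,6-dibromobenzaldehyde | Nc1cc(Br)cc(Br)c1C=O
F6 | step 1 | 3,5-dibromo-2-formylbenzenediazonium hydrogen sulfate | O=Cc1c([N+]#N)cc(Br)cc1Br.OS(=O)(=O)[O-]
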